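| flask | electrophile | nucleophile | free base | protic impurity | remark | time |
|---|---|---|---|---|---|---|
| Tuesday's | 20 mM | 2 equiv | 2.7 equiv | 20 mM | run made earlier |  |
| Friday's | 20 mM | 2 equiv | 10 equiv | 20 mM | run made earlier |  |
| oak | 20 mM | 2.00 equiv | 2.00 equiv | 20.0 mM |  | 2.5 min |
| larch | 20 mM | 2.00 equiv | 8.00 equiv | 20.0 mM |  | 2.5 min |
| ash | 20 mM | 2.00 equiv | 4.00 equiv | 20.0 mM |  | 2.5 min |

| run | time / s | electrophile / % | product / % |
|---|---|---|---|
| Tuesday's | 20.0 | 77.4 | 22.4 |
| Tuesday's | 40.0 | 70.2 | 30.8 |
| Tuesday's | 60.0 | 65.5 | 35.6 |
| Tuesday's | 80.0 | 63.6 | 39.1 |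
| Tuesday's | 120 | 57.7 | 42.7 |
| Friday's | 20.0 | 77.6 | 22.3 |
| Friday's | 40.0 | 70.2 | 30.0 |
| Friday's | 60.0 | 64.7 | 34.5 |
| Friday's | 80.0 | 61.6 | 38.6 |
| Friday's | 120 | 55.2 | 45.0 |

(each reading ± 1 percentage point)



- part of the electrophile that has reacted at the end, oak
- part of the electrophile that has reacted at the end, larch
- part of the electrophile that has reacted at the end, ash
- what raising the equivalents of free base from its lowest to its highest value here does to the part of the electrophile that has reacted (changes below 5 percentage points count as none) (it rises / no change / it falls)

Fold both runs into one number. At each time I take the mean product of Tuesday's and Friday's, 22.3 % at 20.0 s and 43.9 % at 120 s. The time exponent, the percent growth of the reacted part per percent of elapsed time, is then 0.376. An exponent of one is a steady rate; this one lies below it, so across these readings doubling the time multiplies the reacted part by about 1.30.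

Carried to 2.5 min, it gives 47.7 %. Is one number enough? At 60.0 s the exponent gives 33.8 % and the mean reading is 35.1 %, so I attach an error of 1.3 percentage points. Free base does not enter my number: Friday's minus Tuesday's product, averaged over the five readings, is −0.04 points. So I expect no change from oak to larch. Oak's 2.00 equiv of free base lies below Tuesday's 2.7 equiv, with [protic impurity] at 20.0 mM as in both runs, so for oak this is an extension, not a reading.

The forecast gives 47 % for oak, 48 % for larch, 48 % for ash and no change, holding the reaction “effectively zero order in base at 2.7 equiv and above”.

The flasks give 47.2 % for oak, 47.3 % for larch and 47.2 % for ash, a change of 0.13 points, so no change. My exponent's figure stands 0.40 points above larch.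

    nucleophile + acid set free ⇌ protonated nucleophile, settled at all times (K = 26000 /M)
    electrophile + nucleophile → acid set free + product (k = 0.490 /M/s)
    nucleophile + protic impurity → quenched reagent (k = 1.70 /M/s)
    acid set free → by-product carried off (k = 1.20 /s)
    acid set free + free base ⇌ salt of the base (K = 49.0 /M, k = 87.0 /M/s)
    nucleophile ⇌ dormant form (K = 0.810, k = 0.0120 /s)

Just after the start of larch, the nucleophile goes to quenched reagent 3.5 times as fast as it goes to product. At the asked time that ratio is 0.71, with 11 % of the charged nucleophile still free.

For larch left until 10 min, the exponent gives 80.4 %. The computed flask has 74.7 %.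

(The earlier runs and the new flask stem from a simulated flask on assumed constants, and the scatter is random.)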